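**Retrosynthetic overview**
1. 8 ⇒ acylphloroglucinol 7 + 3 × prenyl bromide 5: three C‑prenylations, the last one dearomatising, run in the same pot as ring formation.
2. 7 ⇒ open‑chain tetraketide methyl ester 6: C6→C1 Claisen cyclisation, the ring closure the polyketide synthase performs.
3. 6 ⇒ tetraketide lactone 4 by methoxide opening of the pyranone (4 and 7 are isomers, so methoxide is only a carrier).
4. 4 ⇒ triacetic acid lactone 1 + methyl 3‑phenylpropanoate 2: dianion C‑acylation (starter unit onto a triketide).
5. Ring order: the pyranone of 1 is bought and sacrificed; the only carbocycle of 8 is formed in step 2 and never comes from phloroglucinol.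

Assumption: 8 has no stereocentre and no stereogenic double bond (the quaternary carbon carries two identical prenyl groups), so no stereocontrol is needed; as the route has only two steps, the three ranked risks at the end are the two stages of step 2 and step 1.

**Step 1**
Reactants: 1 4‑hydroxy‑6‑methyl‑2H‑pyran‑2‑one (triacetic acid lactone); 2 methyl 3‑phenylpropanoate
Product: 4 4‑hydroxy‑6‑(2‑oxo‑4‑phenylbutyl)‑2H‑pyran‑2‑one, via dilithio dianion 3 (not isolated)
Conditions: 1 (2.1 equiv), LDA (4.3 equiv), THF–DMPU, −78 °C; then 2 (1.0 equiv), −78 → 0 °C; 2 M HCl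
Reagents that add atoms: methyl 3‑phenylpropanoate (2), COC(=O)CCc1ccccc1
Why: Hauser–Harris dianion acylation (crossed Claisen condensation): the second deprotonation of 1 gives the extended dienolate 3, which is acylated by the ester at its exocyclic CH2 terminus, and the more acidic product is parked as its anion by the sacrificial second equivalent of 3 so that it is not attacked again; no stereocentre is formed.

**Step 2**
Reactants: 4 4‑hydroxy‑6‑(2‑oxo‑4‑phenylbutyl)‑2H‑pyran‑2‑one; 5 prenyl bromide (1‑bromo‑3‑methylbut‑2‑ene)
Product: 8 helilupolone, via triketo ester 6 (not isolated), via acylphloroglucinol 7 (not isolated)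
Conditions: NaOMe (4.0 equiv), MeOH, reflux, Ar; then H2O, 0 °C, prenyl bromide (3.3 equiv); 2 M HCl
Reagents that add atoms: prenyl bromide (5), CC(C)=CCBr
Why: Proposed new method: a telescoped biomimetic cascade in which methoxide reversibly opens the 2‑pyranone to the open‑chain tetraketide ester 6, whose β‑diketonate carbon C6 attacks the only non‑enolised carbonyl (ester C1) in a chalcone‑synthase‑type intramolecular Claisen (Dieckmann) cyclisation made irreversible by loss of methoxide and aromatisation to the phenolate of 7, which is then C‑alkylated three times by prenyl bromide in the protic medium (the alkylation at an already prenylated carbon dearomatises the ring and both possible orders converge on 8); the closest known reaction types are the alkoxide‑induced recyclisation of 6‑(2‑oxoalkyl)‑4‑hydroxy‑2‑pyranones and the strong‑base Claisen cyclisation of 3,5,7‑triketo esters to acylphloroglucinols, together with the alkaline dearomatising triprenylation of acylphloroglucinols to lupulones; no stereocentre is formed because the quaternary carbon carries two identical prenyl groups.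

**Compound list**
1 | 4‑hydroxy‑6‑methyl‑2H‑pyran‑2‑one (triacetic acid lactone) | CC1=CC(O)=CC(=O)O1 | starting material
2 | methyl 3‑phenylpropanoate | COC(=O)CCc1ccccc1 | starting material
3 | dilithium salt of the dianion of 1 (4‑oxido, 6‑CH2 carbanion) | [Li+].[Li+].[CH2-]C1=CC([O-])=CC(=O)O1 | intermediate
4 | 4‑hydroxy‑6‑(2‑oxo‑4‑phenylbutyl)‑2H‑pyran‑2‑one (tetraketide lactone) | O=C(CCc1ccccc1)CC1=CC(O)=CC(=O)O1 | intermediate
5 | 1‑bromo‑3‑methylbut‑2‑ene (prenyl bromide) | CC(C)=CCBr | starting material
6 | methyl 3,5,7‑trioxo‑9‑phenylnonanoate (present as its sodium enolates) | COC(=O)CC(=O)CC(=O)CC(=O)CCc1ccccc1 | intermediate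
7 | 3‑phenyl‑1‑(2,4,6‑trihydroxyphenyl)propan‑1‑one (present as its sodium phenolate) | O=C(CCc1ccccc1)c1c(O)cc(O)cc1O | intermediate
8 | helilupolone, 3,5‑dihydroxy‑4,6,6‑tris(3‑methylbut‑2‑en‑1‑yl)‑2‑(3‑phenylpropanoyl)cyclohexa‑2,4‑dien‑1‑one (achiral) | CC(C)=CCC1=C(O)C(CC=C(C)C)(CC=C(C)C)C(=O)C(C(=O)CCc2ccccc2)=C1O | target

**Step count and risks**
Total steps: 2. Longest linear sequence: 2 (1 + 2 → 4 → 8).

Risk 1, step 2, ring‑forming stage. The pyranone anion may resist methoxide, or the tetraketide may close the stilbene‑synthase way (C2→C7 aldol) to a resorcylate ester. The fallback makes the open‑chain ester without a pyranone and cyclises it on its own. It sets out from 2: the dianion of acetylacetone (NaH, then n‑BuLi, THF, 0 °C, 2 equiv of dianion per ester) is acylated by 2 to give 8‑phenyloctane‑2,4,6‑trione F1. Its trianion (LDA 3.1 equiv, THF, 0 °C) is carboxylated with CO2 at the methyl terminus, the less substituted site, to give 3,5,7‑trioxo‑9‑phenylnonanoic acid F2. F2 is esterified cold with TMSCHN2 (MeOH–toluene, 0 °C) to give 6, now isolated. 2 M aqueous KOH at room temperature closes 6 by Claisen condensation, and acidification gives 7 as an isolated solid. The fallback comes back to the route at 7, which is prenylated as in the second half of step 2.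

Risk 2, step 2, prenylation stage. Over‑alkylation to a tetraprenyl compound, O‑alkylation and solvolysis of the bromide are all possible in the crude cascade mixture. The fallback sets out from 7, isolated by acidifying the step‑2 mixture before any bromide is added, and installs the prenyl groups in the biosynthetic order by two different bond‑forming modes. Prenyl bromide (2.1 equiv) in 10 % aqueous KOH at 0 °C gives 3‑phenyl‑1‑[2,4,6‑trihydroxy‑3,5‑bis(3‑methylbut‑2‑en‑1‑yl)phenyl]propan‑1‑one F3. A Pd(0)‑catalysed dearomatising Tsuji–Trost prenylation (Pd(PPh3)4 5 mol %, prenyl acetate 1.2 equiv, DBU, THF, rt) then delivers the third prenyl group at the less hindered terminus of the π‑prenyl complex; any O‑prenyl ether re‑ionises and funnels to the C‑product. The fallback comes back to the route at 8.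

Risk 3, step 1. The ester 2 is enolisable, so proton transfer to 3 or self‑condensation may cut the yield. The fallback replaces the Claisen acylation by aldol addition and oxidation. It sets out from 1: dianion 3 (LDA 2.1 equiv, no sacrificial equivalent needed) adds to 3‑phenylpropanal at −78 °C to give racemic 4‑hydroxy‑6‑(2‑hydroxy‑4‑phenylbutyl)‑2H‑pyran‑2‑one F4, whose carbinol centre is destroyed at once. IBX (DMSO, rt) oxidises the secondary alcohol to the ketone, and the fallback comes back to the route at 4.

**Further compounds**
F1 | step 2 | 8‑phenyloctane‑2,4,6‑trione | CC(=O)CC(=O)CC(=O)CCc1ccccc1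
F2 | step 2 | 3,5,7‑trioxo‑9‑phenylnonanoic acid | OC(=O)CC(=O)CC(=O)CC(=O)CCc1ccccc1
F3 | step 2 | 3‑phenyl‑1‑[2,4,6‑trihydroxy‑3,5‑bis(3‑methylbut‑2‑en‑1‑yl)phenyl]propan‑1‑one | CC(C)=CCc1c(O)c(CC=C(C)C)c(O)c(C(=O)CCc2ccccc2)c1O
F4 | step 1 | 4‑hydroxy‑6‑(2‑hydroxy‑4‑phenylbutyl)‑2H‑pyran‑2‑one (racemic) | OC(CCc1ccccc1)CC1=CC(O)=CC(=O)O1
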